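At the time of reading, 2.5 d after the start in eta, gamma and theta, I wanted the amount of target in those flasks, and also in epsilon, a tank read at steady state with 2.5 d in it on average; the amounts are the same in each set-up. For eta, where starting material is fed at a steady rate, I began with how much of it stands unreacted.

| flask | starting material | other conformer | remark | time |
|---|---|---|---|---|
| north | 0.050 M | 0.25 equiv | run made earlier |  |
| west | 0.050 M | 0.12 equiv | run made earlier |  |
| south-east | 0.050 M | 0.50 equiv | run made earlier |  |
| north-east | 0.10 M | 0.25 equiv | run made earlier |  |
| eta | 0.050 M (fed, over 2.50 d) | 0.250 equiv | all but starting material at the start; starting material goes in evenly over 2.50 d, the run ends at 2.5 d | 2.5 d |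
| epsilon | 0.050 M | 0.250 equiv | a single well-mixed tank run continuously and read at steady state, 2.5 d in it on average |  |
| gamma | 0.050 M | 0.250 equiv (fed, over 2.50 d) | a stirred flask in which other conformer is dosed at a steady rate over 2.50 d without added volume, worked up at 2.5 d | 2.5 d |
| theta | 0.050 M | 0.250 equiv | a closed flask charged with all of it at once and left for 2.5 d | 2.5 d |

| run | time / h | target / % | starting material / % |
|---|---|---|---|
| north | 10.0 | 22.9 | 2.8 |
| north | 20.0 | 23.8 | 0 |
| north | 25.0 | 23.7 | 0 |
| north | 40.0 | 23.4 | 0.2 |
| west | 12.0 | 23.6 | 1.9 |
| west | 25.0 | 23.8 | 0 |
| west | 40.0 | 23.7 | 0.4 |
| west | 50.0 | 23.3 | 0 |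
| south-east | 6.00 | 20.1 | 7.6 |
| south-east | 15.0 | 23.6 | 0.2 |
| south-east | 30.0 | 23.8 | 0 |
| south-east | 50.0 | 23.4 | 0 |
| north-east | 6.00 | 17.9 | 9.8 |
| north-east | 15.0 | 21.4 | 0.1 |
| north-east | 30.0 | 21.5 | 0.3 |
| north-east | 50.0 | 22.3 | 0.1 |

(scatter of a reading: 0.5 percentage points)

- percent here means starting material units held: one side product counts as two
- the stated concentrations are those of everything mixed, before any reaction; amounts are the same in each set-up
- the earlier runs were read with a standard deviation of 0.5 percentage points
- steps under discussion: starting material <-> other conformer; starting material -> target; other conformer -> isomer of the product; target <-> isomer of the product; starting material + target -> side product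
- the feed brings no volume worth counting
- the earlier runs were made in a closed, stirred flask

* the set-up with the highest amount of target at the outlet or at the end, in percent of the starting material and other conformer together put in ("none" if the first two lie within 2 percentage points) (eta / epsilon / gamma / theta / none)
* amount of target at the outlet or at the end, in percent of the starting material and other conformer together put in, eta
* amount of target at the outlet or at the end, in percent of the starting material and other conformer together put in, epsilon
* amount of target at the outlet or at the end, in percent of the starting material and other conformer together put in, gamma
* amount of target at the outlet or at the end, in percent of the starting material and other conformer together put in, theta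

The north run held 80.0% of its charge as starting material and read 2.8% at 10.0 h. I treated the decay as pseudo-first-order and read a lifetime:

lifetime = time / ln(share / reading) = 2.98 h

The south-east run, with a different charge, reads 2.76 h the same way.

I then drew [starting material] against time in eta. The curve leaves zero with a slope equal to the feed rate:

feed rate = 8.333 × 10⁻⁴ M h⁻¹

That tangent meets the final level after one lifetime, which is where the knee lies. The lifetime is far shorter than the feed, which spans 20.1 lifetimes, so the curve runs flat into the level at which feed and loss balance:

standing level = feed rate × lifetime = 0.002486 M

This standing level, feed rate times lifetime, is 3.98% of the charge, and it still stands when eta ends, since the feed runs up to 2.50 d.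

The north run levelled at 23.7% target at 25.0 h, and the west and south-east runs read 23.8% and 23.8% on their plateaus. I assumed that eta loses as much to side product as the north run, and applied that plateau to the part that had reacted:

target in eta = 23.7% × (1 − 3.98%) = 22.8%

The forecast gave 22.7% for eta (21.5% to 23.8%), 21.8% for epsilon, 23.5% for gamma and 23.6% for theta, with best none. Its ground for eta was “about 4% starting material remains unreacted at the end”, and my own figure was 22.8%.

    starting material ⇌ other conformer (K = 0.230, k = 0.220 h⁻¹)
    starting material → target (k = 0.110 h⁻¹)
    other conformer → isomer of the product (k = 15.0 h⁻¹)
    target ⇌ isomer of the product (K = 2.80, k = 0.180 h⁻¹)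
    starting material + target → side product (k = 2.70 L mol⁻¹ h⁻¹)

The flasks gave 22.5% in eta, 20.9% in epsilon, 23.6% in gamma and 23.6% in theta, so the answer was none. Eta's highest [starting material] was 0.00251 M, against my standing level of 0.00249 M, and it ended with 3.77% of the charge as starting material. In epsilon the outflow adds to the loss, with 2.5 d in the tank on average, so the standing level becomes 0.00249 M / (1 + lifetime / 2.5 d) = 0.002372 M. The tank held 0.00229 M, which is 3.67% of the charge.

The runs were generated by integration for substances that don't exist, noise included.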